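**Retrosynthetic overview**
- The last C–C bond made is the exocyclic CH2–C4 bond to the six-membered ring: reductive Knoevenagel union of a gem-diprenyl acylphloroglucinol (through its only free ring CH) with a cyclopentanecarbaldehyde, then desilylation.
- The six-membered ring is never closed in the route: it is bought as phloroglucinol, C-acylated, then dearomatised by double C-prenylation at one carbon.
- The cyclopentane (C1 bears the exocyclic CH2, C2 = C(OH)CH3, C5 = CH–isopropenyl) is the only ring closed and therefore the last. The C1–C2 bond (aldol) and the C5–isopropenyl bond (1,4-addition) are made in one Rh/(S)-BINAP operation from achiral tert-butyl (E)-6-oxohept-2-enoate, itself a cross-metathesis product.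
- Enabling feature: the exocyclic carbon on C1 is 1,3 to the tertiary hydroxyl on C2, and C5 is β to it. With that carbon as an ester, C1 is the α-carbon of a carbonyl flanked by an aldol acceptor (C2) and a Michael terminus (C5); the cis-OH/trans-isopropenyl pattern is what a chelated (Z)-enolate aldol delivers.

Key step: step 4

Assumption: Rh/(S)-BINAP is taken to deliver the alkenyl group to the α-si face of an acyclic (E)-enoate, as in the accepted model for acyclic acceptors; if the first run shows the opposite sense, (R)-BINAP is used and nothing else changes.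

**Step 1**
Reactants: 1 phloroglucinol; 2 isobutyryl chloride
Product: 3 2-methyl-1-(2,4,6-trihydroxyphenyl)propan-1-one (phlorisobutyrophenone)
Conditions: AlCl3 (4 equiv), PhNO2, rt → 60 °C; ice/aq. HCl
Reagents that add atoms: isobutyryl chloride 2, CC(C)C(Cl)=O
Why: Friedel–Crafts C-acylation of the very electron-rich arene stops after one acyl group because the aluminium-complexed aryl ketone is deactivated.

**Step 2**
Reactants: 3 phlorisobutyrophenone; 4 prenyl bromide
Product: 6 3,5-dihydroxy-2-(2-methylpropanoyl)-6,6-bis(3-methylbut-2-en-1-yl)cyclohexa-2,4-dien-1-one, via monoprenyl phlorisobutyrophenone 5 (not isolated)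
Conditions: NaOMe (2.2 equiv), MeOH, 0 °C; 4 (2.05 equiv) added slowly, → rt; aq. HCl; chromatography
Reagents that add atoms: prenyl bromide 4, CC(C)=CCBr
Why: Dearomative double C-alkylation of the acylphloroglucinol phenolate, in which the first prenyl group makes its own ring carbon the more nucleophilic site so that the second should enter there, the aromatic 3,5-diprenyl isomer and triprenylated material being the expected by-products to be removed by chromatography.

**Step 3**
Reactants: 7 hex-5-en-2-one; 8 tert-butyl acrylate
Product: 9 tert-butyl (2E)-6-oxohept-2-enoate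
Conditions: Hoveyda–Grubbs II (2 mol%), 8 (3 equiv), CH2Cl2, 40 °C
Reagents that add atoms: tert-butyl acrylate 8, C=CC(=O)OC(C)(C)C
Why: Olefin cross-metathesis of a terminal alkene with an acrylate (type I with type II partner) should give the thermodynamically favoured (E)-enoate selectively, with ethylene lost.

**Step 4**
Reactants: 9 tert-butyl (2E)-6-oxohept-2-enoate; 10 isopropenylboronic acid pinacol ester
Product: 13 tert-butyl (1S,2R,5R)-2-hydroxy-2-methyl-5-(prop-1-en-2-yl)cyclopentane-1-carboxylate, via rhodium enolate 11 (not isolated), via rhodium aldolate 12 (not isolated)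
Conditions: [Rh(cod)OH]2 (2.5 mol%), (S)-BINAP (6 mol%), 10 (2.5 equiv), KOH (10 mol%), H2O (5 equiv), 1,4-dioxane, 70 °C
Reagents that add atoms: isopropenylboronic acid pinacol ester 10, CC(=C)B1OC(C)(C)C(C)(C)O1
Why: Proposed new method: an alkenyl–Rh(I)/(S)-BINAP species formed by transmetalation from boron should insert the (E)-enoate C=C enantioselectively (alkenyl to C3 of 9, the later ring C5) to give the O-bound (Z)-rhodium enolate 11, whose α-carbon adds to the tethered methyl ketone before it is protonated, after which water releases 13 from aldolate 12 and regenerates Rh–OH; the closest known reaction type is the Rh/BINAP-catalysed tandem conjugate addition–aldol cyclisation of keto-enones with arylboronic acids, together with the Hayashi–Miyaura 1,4-addition of alkenylboron reagents to enoates, and what is new is an ester-derived rhodium enolate and an α-branched alkenyl group in the tandem process. The cyclopentane closes by a 5-(enolexo)-exo-trig aldol addition (C1–C2 bond). The isopropenyl-bearing centre (C5, R) is set by the ligand, which by the quadrant model delivers the alkenyl group to the α-si face of the acyclic (E)-acceptor. C1 and C2 follow from a rhodium-bridged chair-like (Zimmerman–Traxler) transition state: chelation of the enolate and ketone oxygens forces the ester and the new hydroxyl cis, and allylic 1,3-strain in the (Z)-enolate puts the C5–H in the enolate plane so that the ketone reaches the face opposite to the isopropenyl group (ester trans to isopropenyl). The step needs aldol capture to outrun protonation of 11 and needs the ketone to survive the alkenyl-rhodium; the five-membered tether and the small amount of water should secure the first, the inertness of alkenyl–Rh(I) towards ketones the second, and the tert-butyl ester resists the catalytic hydroxide.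

**Step 5**
Reactants: 13 hydroxy ester; 14 triethylsilyl trifluoromethanesulfonate
Product: 15 tert-butyl (1S,2R,5R)-2-methyl-5-(prop-1-en-2-yl)-2-[(triethylsilyl)oxy]cyclopentane-1-carboxylate
Conditions: TESOTf (1.3 equiv), 2,6-lutidine (2.5 equiv), CH2Cl2, −78 → −20 °C
Reagents that add atoms: triethylsilyl trifluoromethanesulfonate 14, CC[Si](CC)(CC)OS(=O)(=O)C(F)(F)F
Why: Silyl triflate/2,6-lutidine silylation of the hindered tertiary alcohol at low temperature leaves the tert-butyl ester intact and removes the free β-hydroxyl that would allow retro-aldol cleavage or dehydration once C1 carries a formyl group.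

**Step 6**
Reactants: 15 silyl ether ester
Product: 17 (1S,2R,5R)-2-methyl-5-(prop-1-en-2-yl)-2-[(triethylsilyl)oxy]cyclopentane-1-carbaldehyde, via aluminium hemiacetal 16 (not isolated)
Conditions: DIBAL-H (1.3 equiv), toluene, −78 °C; MeOH, then aq. Rochelle salt
Reagents that add atoms: none
Why: Partial reduction of the ester with DIBAL-H relies on the tetrahedral aluminium hemiacetal of the bulky tert-butyl ester persisting at −78 °C until the quench, the α-stereocentre being untouched.

**Step 7**
Reactants: 17 aldehyde; 6 gem-diprenyl acylphloroglucinol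
Product: 19 3,5-dihydroxy-4-({(1S,2R,5R)-2-methyl-5-(prop-1-en-2-yl)-2-[(triethylsilyl)oxy]cyclopentyl}methyl)-2-(2-methylpropanoyl)-6,6-bis(3-methylbut-2-en-1-yl)cyclohexa-2,4-dien-1-one, via alkylidene trione 18 (not isolated)
Conditions: L-proline (20 mol%), Hantzsch ester (1.2 equiv), CH2Cl2, rt
Reagents that add atoms: none
Why: Organocatalytic three-component reductive alkylation (Knoevenagel condensation to the alkylidene trione, then conjugate hydride transfer from the Hantzsch ester) joins the aldehyde to the only nucleophilic ring CH of 6 without a new stereocentre, and any enamine-mediated equilibration at the aldehyde α-carbon should return the all-trans arrangement already present.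

**Step 8**
Reactants: 19 silyl-protected coupling product
Product: 20 3,5-dihydroxy-4-{[(1S,2R,5R)-2-hydroxy-2-methyl-5-(prop-1-en-2-yl)cyclopentyl]methyl}-2-(2-methylpropanoyl)-6,6-bis(3-methylbut-2-en-1-yl)cyclohexa-2,4-dien-1-one (CNP0290578.2)
Conditions: HF·pyridine, pyridine/THF, 0 °C → rt
Reagents that add atoms: none
Why: Fluoride-induced cleavage of the tertiary silyl ether under buffered conditions should leave the prenyl and isopropenyl groups, the tertiary alcohol and the enolised triketone untouched.

**Compound list**
1 | phloroglucinol (benzene-1,3,5-triol) | Oc1cc(O)cc(O)c1 | starting material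
2 | isobutyryl chloride (2-methylpropanoyl chloride) | CC(C)C(Cl)=O | starting material
3 | 2-methyl-1-(2,4,6-trihydroxyphenyl)propan-1-one | CC(C)C(=O)c1c(O)cc(O)cc1O | intermediate
4 | prenyl bromide (1-bromo-3-methylbut-2-ene) | CC(C)=CCBr | starting material
5 | 2-methyl-1-[2,4,6-trihydroxy-3-(3-methylbut-2-en-1-yl)phenyl]propan-1-one | CC(C)C(=O)c1c(O)cc(O)c(CC=C(C)C)c1O | intermediate (not isolated)
6 | 3,5-dihydroxy-2-(2-methylpropanoyl)-6,6-bis(3-methylbut-2-en-1-yl)cyclohexa-2,4-dien-1-one | CC(C)C(=O)C1=C(O)C=C(O)C(CC=C(C)C)(CC=C(C)C)C1=O | intermediate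
7 | hex-5-en-2-one | CC(=O)CCC=C | starting material
8 | tert-butyl acrylate | C=CC(=O)OC(C)(C)C | starting material
9 | tert-butyl (2E)-6-oxohept-2-enoate | CC(=O)CC/C=C/C(=O)OC(C)(C)C | intermediate
10 | isopropenylboronic acid pinacol ester (4,4,5,5-tetramethyl-2-(prop-1-en-2-yl)-1,3,2-dioxaborolane) | CC(=C)B1OC(C)(C)C(C)(C)O1 | starting material
11 | rhodium(I) (Z)-enolate of tert-butyl (3R)-6-oxo-3-(prop-1-en-2-yl)heptanoate, (S)-BINAP on rhodium not drawn | C=C(C)[C@H](CCC(C)=O)/C=C(/OC(C)(C)C)O[Rh] | intermediate (not isolated)
12 | rhodium(I) alkoxide (aldolate) of 13, (S)-BINAP on rhodium not drawn | C=C(C)[C@@H]1CC[C@@](C)(O[Rh])[C@H]1C(=O)OC(C)(C)C | intermediate (not isolated)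
13 | tert-butyl (1S,2R,5R)-2-hydroxy-2-methyl-5-(prop-1-en-2-yl)cyclopentane-1-carboxylate | C=C(C)[C@@H]1CC[C@@](C)(O)[C@H]1C(=O)OC(C)(C)C | intermediate
14 | triethylsilyl trifluoromethanesulfonate | CC[Si](CC)(CC)OS(=O)(=O)C(F)(F)F | starting material
15 | tert-butyl (1S,2R,5R)-2-methyl-5-(prop-1-en-2-yl)-2-[(triethylsilyl)oxy]cyclopentane-1-carboxylate | C=C(C)[C@@H]1CC[C@@](C)(O[Si](CC)(CC)CC)[C@H]1C(=O)OC(C)(C)C | intermediate
16 | diisobutylaluminium hemiacetal of 15 (hemiacetal carbon undefined) | C=C(C)[C@@H]1CC[C@@](C)(O[Si](CC)(CC)CC)[C@H]1C(OC(C)(C)C)O[Al](CC(C)C)CC(C)C | intermediate (not isolated)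
17 | (1S,2R,5R)-2-methyl-5-(prop-1-en-2-yl)-2-[(triethylsilyl)oxy]cyclopentane-1-carbaldehyde | C=C(C)[C@@H]1CC[C@@](C)(O[Si](CC)(CC)CC)[C@H]1C=O | intermediate
18 | alkylidene trione from 6 and 17 (Knoevenagel adduct, alkene geometry undefined) | C=C(C)[C@@H]1CC[C@@](C)(O[Si](CC)(CC)CC)[C@H]1C=C1C(=O)C(CC=C(C)C)(CC=C(C)C)C(=O)C(C(=O)C(C)C)=C1O | intermediate (not isolated)
19 | 3,5-dihydroxy-4-({(1S,2R,5R)-2-methyl-5-(prop-1-en-2-yl)-2-[(triethylsilyl)oxy]cyclopentyl}methyl)-2-(2-methylpropanoyl)-6,6-bis(3-methylbut-2-en-1-yl)cyclohexa-2,4-dien-1-one | C=C(C)[C@@H]1CC[C@@](C)(O[Si](CC)(CC)CC)[C@H]1CC1=C(O)C(CC=C(C)C)(CC=C(C)C)C(=O)C(C(=O)C(C)C)=C1O | intermediate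
20 | 3,5-dihydroxy-4-{[(1S,2R,5R)-2-hydroxy-2-methyl-5-(prop-1-en-2-yl)cyclopentyl]methyl}-2-(2-methylpropanoyl)-6,6-bis(3-methylbut-2-en-1-yl)cyclohexa-2,4-dien-1-one | C=C(C)[C@@H]1CC[C@@](C)(O)[C@H]1CC1=C(O)C(CC=C(C)C)(CC=C(C)C)C(=O)C(C(=O)C(C)C)=C1O | target
21 | (4R)-limonene 1,2-oxide, cis/trans mixture at the epoxide (used only in the fallback for step 4) | CC12CC[C@H](CC1O2)C(C)=C | starting material

**Totals**
Total step count: 8. Longest linear sequence: 6 steps (steps 3–8, from hex-5-en-2-one).

**Steps most likely to fail, with fallbacks**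

Step 4 (key step). The rhodium enolate may be protonated before the aldol closure, leaving the open-chain 1,4-adduct. Transmetalation of the α-branched alkenylboronate may be slow against protodeboronation, and facial control with an alkenyl group may be insufficient. The fallback uses known chemistry and takes the stereocentre from the chiral pool. It sets out from 21, commercial (4R)-limonene 1,2-oxide, and does not use 9. Periodic acid (HIO4·2H2O, THF/H2O, 0 °C) opens and cleaves the epoxide to (3R)-6-oxo-3-(prop-1-en-2-yl)heptanal F1, which already carries the isopropenyl centre in the required configuration. Intramolecular aldol addition of this 1,6-keto aldehyde (5-enolexo; cat. KOH, MeOH, −10 °C, stopped before dehydration) closes the cyclopentane to (1S,2R,5R)-2-hydroxy-2-methyl-5-(prop-1-en-2-yl)cyclopentane-1-carbaldehyde F2. The hydrogen-bonded cis-ketol, with the formyl group trans to both neighbouring carbon substituents, is the expected thermodynamic aldol. Silylation as in step 5 (14, 2,6-lutidine, −78 °C) comes back to the route at 17.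

Step 2. The second prenyl group may enter at the unsubstituted ring carbon (aromatisation to the 3,5-diprenyl isomer), or a third may be taken up, so that little of the gem-diprenyl compound forms. The fallback moves the dearomatisation to the end and sets out from 3 and 17. Condensation and hydride transfer as in step 7 (L-proline, Hantzsch ester, 3 in excess) should give 2-methyl-1-[2,4,6-trihydroxy-3-({(1S,2R,5R)-2-methyl-5-(prop-1-en-2-yl)-2-[(triethylsilyl)oxy]cyclopentyl}methyl)phenyl]propan-1-one F3. NaOMe/MeOH with 4 (2.1 equiv) then prenylates the only free ring carbon to the fully substituted arene, the monoprenyl derivative of F3, F4 (not isolated). The second prenyl group should dearomatise at the prenyl-bearing carbon, not at the carbon carrying the bulky cyclopentylmethyl group. This comes back to the route at 19, before step 8.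

Step 6. Reduction of the hindered tert-butyl ester may be incomplete at −78 °C, or the hemiacetal may collapse on warming and be over-reduced to the primary alcohol. The fallback replaces partial reduction by full reduction and re-oxidation and sets out from 15. LiAlH4 (THF, 0 °C → rt) gives {(1R,2R,5R)-2-methyl-5-(prop-1-en-2-yl)-2-[(triethylsilyl)oxy]cyclopentyl}methanol F5. Dess–Martin periodinane (NaHCO3, CH2Cl2, 0 °C) then comes back to the route at 17.

**Further compounds**
F1 | step 4 | (3R)-6-oxo-3-(prop-1-en-2-yl)heptanal | C=C(C)[C@H](CCC(C)=O)CC=O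
F2 | step 4 | (1S,2R,5R)-2-hydroxy-2-methyl-5-(prop-1-en-2-yl)cyclopentane-1-carbaldehyde | C=C(C)[C@@H]1CC[C@@](C)(O)[C@H]1C=O
F3 | step 2 | 2-methyl-1-[2,4,6-trihydroxy-3-({(1S,2R,5R)-2-methyl-5-(prop-1-en-2-yl)-2-[(triethylsilyl)oxy]cyclopentyl}methyl)phenyl]propan-1-one | C=C(C)[C@@H]1CC[C@@](C)(O[Si](CC)(CC)CC)[C@H]1Cc1c(O)cc(O)c(C(=O)C(C)C)c1O
F4 | step 2 | 2-methyl-1-[2,4,6-trihydroxy-3-(3-methylbut-2-en-1-yl)-5-({(1S,2R,5R)-2-methyl-5-(prop-1-en-2-yl)-2-[(triethylsilyl)oxy]cyclopentyl}methyl)phenyl]propan-1-one | C=C(C)[C@@H]1CC[C@@](C)(O[Si](CC)(CC)CC)[C@H]1Cc1c(O)c(CC=C(C)C)c(O)c(C(=O)C(C)C)c1O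
F5 | step 6 | {(1R,2R,5R)-2-methyl-5-(prop-1-en-2-yl)-2-[(triethylsilyl)oxy]cyclopentyl}methanol | C=C(C)[C@@H]1CC[C@@](C)(O[Si](CC)(CC)CC)[C@H]1CO
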